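Wednesday's run, the richest in reagent, ended with substrate at 22% and first product at 44%, and that pair can be read for more than itself.

| setting | Saturday's | Thursday's | Wednesday's | elm | ash | maple |
|---|---|---|---|---|---|---|
| substrate | 20 mM | 20 mM | 20 mM | 20 mM | 20 mM | 20 mM |
| reagent | 30 mM | 42 mM | 75 mM | 24.0 mM | 80.0 mM | 60.0 mM |
| remark | run made earlier | run made earlier | run made earlier |  |  |  |
| time |  |  |  | 3.0 min | 3.0 min | 3.0 min |

| run | time / min | bis adduct / % | first product / % | substrate / % |
|---|---|---|---|---|
| Saturday's | 0.667 | 18 | 40 | 43 |
| Saturday's | 1.33 | 13 | 43 | 43 |
| Saturday's | 2.00 | 11 | 44 | 45 |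
| Saturday's | 2.50 | 15 | 41 | 40 |
| Saturday's | 3.00 | 15 | 41 | 41 |
| Thursday's | 0.667 | 19 | 44 | 36 |
| Thursday's | 1.33 | 20 | 43 | 36 |
| Thursday's | 2.00 | 20 | 46 | 33 |
| Thursday's | 2.50 | 26 | 46 | 35 |
| Thursday's | 3.00 | 18 | 45 | 37 |
| Wednesday's | 0.250 | 20 | 42 | 37 |
| Wednesday's | 0.417 | 24 | 43 | 28 |
| Wednesday's | 0.833 | 29 | 45 | 27 |
| Wednesday's | 1.50 | 32 | 43 | 26 |
| Wednesday's | 3.00 | 36 | 44 | 22 |

(standard deviation of a reading: 2 percentage points)

- the analysis behind the earlier runs scatters by 2 percentage points, standard deviation

- which of these holds the largest part of the substrate at the end of elm (bis adduct / substrate / first product)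
- which of these holds the largest part of the substrate at the end of ash (bis adduct / substrate / first product)
- which of these holds the largest part of the substrate at the end of maple (bis adduct / substrate / first product)
- final bis adduct in ash, as a percentage of the substrate charged

Write s, m and d for substrate, first product and bis adduct as fractions of the substrate charged. In ash, with 4.00 equivalents of reagent, the main step by itself turns substrate into first product and makes no bis adduct. Add the second step, first product with reagent to bis adduct. If each step is first order in its partner, both draw on the same reagent, so reagent and time cancel from the ratio of their rates and m becomes a function of s: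

m = (s^κ − s)/(1 − κ), d = 1 − s − m

A first answer of κ = 0.667 puts the peak of the curve at m = 44.4%, s = 29.6%, against Wednesday's reading of first product 45% at substrate 27%. Putting that answer back into the end of Wednesday's run gives:

κ = ln(s + m(1 − κ))/ln s = 0.663

This κ, the second step's rate constant over the first's, is the selectivity factor, a reading with the scatter of its readings. On these two steps d climbs as s falls, and ash has more reagent than the 2 equivalents bis adduct takes.

The rest of the flask shows in the runs: counting one reagent for each first product and two for each bis adduct, Wednesday's end readings account for 30.9% of the reagent charged, yet substrate read 26% at 1.50 min and 22% at 3.00 min. The end of s must therefore come from the runs. A power law through the last readings of Thursday's and Wednesday's runs gives, for ash: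

s = 20.8%, m = 43.1%, d = 36.2%

The forecast, holding that “the three runs lie on one consecutive-reaction curve”, names substrate for elm, first product for ash and first product for maple. It puts bis adduct in ash at 37% against 36.2% here, with the second step about 0.65 as fast as the first against 0.663 here.

The flasks end with substrate largest in elm, first product in ash and first product in maple, and ash holds bis adduct at 34.5%.

substrate + reagent → first product + by-product (k = 3.50 L mol⁻¹ s⁻¹); reagent + first product → bis adduct + by-product (k = 2.30 L mol⁻¹ s⁻¹); 2 reagent → homo dimer (k = 2.70 L mol⁻¹ s⁻¹) From the substrate of 21.8% in ash, κ gives first product 43.4% against 43.6% in the flask. The neighbour of ash charged with 320 mM of reagent ends at substrate 6.8%, where κ gives first product 29.7% and bis adduct 63.5%. That neighbour holds 30.0% of first product and 63.2% of bis adduct.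

(The earlier runs and the new flask are calculated with constants of no real substance; the scatter is artificial.)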